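**Retrosynthetic overview**

- Locants: ring C1 (methyl-bearing sp2 carbon), C2 (=CH), C3, C4 (stereocentre), C5, C6; chain C7 (bearing =CH2) to C27. Target 38 is cut at C11–C12 into alkenyl iodide 20 and the keto alkylzinc 37 (Negishi coupling). The chain stereocentres come from the chiral pool: C15 from (R)-citronellyl bromide, C19 from (S)-3-bromo-2-methylpropan-1-ol, C23 from (S)-citronellyl bromide.
- Both Z trisubstituted alkenes (ring C1=C2, chain C10=C11) come from one reagent, (2Z)-1-bromo-3-iodobut-2-ene 4. It alkylates the imide dienolate (C3–C4 bond) and later the methyl ketone 17 (C8–C9 bond).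
- The only ring is made in step 5 from acyclic imide 10. The vinyl group on C4 (C5=C6) is hydroborated and the borane is coupled intramolecularly with the alkenyl iodide at C1, which forms the C1(sp2)–C6(sp3) ring bond.
- Enabling feature: in the cyclohexene, C3 and C6 are necessarily cis across C1=C2, so a Z-configured C3–C2=C1(I)–CH3 arm and a two-carbon C5–C6 arm on C4 converge on C1/C6. Without the double bond C2 and C6 would be enantiotopic, so placing C1=C2 before closure is what makes C4 a defined R centre; C4 itself is set one step earlier by Evans alkylation, and the oxazolidinone is removed in step 6.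
- Ring order: no ring before step 5; the cyclohexene in step 5; no further ring.

Key step: step 5

Remark: the chain double bond C10=C11 is read from the SMILES as Z (C9 and C12 cis), the same geometry as in the ring alkene, which is why one Z-iodobutenyl reagent can serve both.

**Route**

Step 1
Reactants: 1 but-2-yn-1-ol
Product: 3 (2Z)-3-iodobut-2-en-1-ol, via cyclic alkenylalanate 2 (not isolated)
Conditions: NaAlH2(OCH2CH2OMe)2 (1.5 equiv), THF, 0 °C to rt; then I2, THF, −78 to 0 °C
Reagents that add atoms: iodine, II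
Why: Hydroxyl-directed trans-hydroalumination of the propargylic alcohol puts hydride on C2 and aluminium on C3 inside a five-membered alanate, and iodinolysis with retention places iodine cis to the CH2OH group (hydroalumination–iodination of a propargylic alcohol), which fixes the Z geometry used twice later.

Step 2
Reactants: 3 (2Z)-3-iodobut-2-en-1-ol
Product: 4 (2Z)-1-bromo-3-iodobut-2-ene
Conditions: CBr4, PPh3, CH2Cl2, 0 °C
Reagents that add atoms: carbon tetrabromide, BrC(Br)(Br)Br
Why: Appel bromination converts the primary allylic alcohol into the bromide under neutral conditions without touching the alkenyl iodide or its geometry.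

Step 3
Reactants: 5 (4S)-4-benzyl-1,3-oxazolidin-2-one; 6 (2E)-but-2-enoyl chloride
Product: 8 (4S)-4-benzyl-3-[(2E)-but-2-enoyl]-1,3-oxazolidin-2-one, via lithium oxazolidinide 7 (not isolated)
Conditions: n-BuLi, THF, −78 °C; then 6, −78 to 0 °C
Reagents that add atoms: none
Why: N-Acylation of the lithiated Evans oxazolidinone with an acid chloride at low temperature is the standard entry to N-enoyl imides.

Step 4
Reactants: 8 (4S)-4-benzyl-3-[(2E)-but-2-enoyl]-1,3-oxazolidin-2-one; 4 (2Z)-1-bromo-3-iodobut-2-ene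
Product: 10 (4S)-4-benzyl-3-[(2S,4Z)-2-ethenyl-5-iodohex-4-enoyl]-1,3-oxazolidin-2-one, via sodium dienolate 9 (not isolated)
Conditions: NaN(SiMe3)2 (1.1 equiv), THF, −78 °C; then 4 (1.5 equiv), −78 to −50 °C; cold pH 7 buffer
Reagents that add atoms: none
Why: γ-Deprotonation of the N-crotonyl imide gives the chelated (Z)-sodium dienolate, which should be alkylated at the α-carbon by the allylic bromide on the face opposite the benzyl group (Evans deconjugative asymmetric alkylation); this sets C4 (2S in 10, the future R ring centre) and leaves the vinyl group that becomes C5–C6.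

Step 5
Reactants: 10 (4S)-4-benzyl-3-[(2S,4Z)-2-ethenyl-5-iodohex-4-enoyl]-1,3-oxazolidin-2-one
Product: 12 (4S)-4-benzyl-3-[(1R)-4-methylcyclohex-3-ene-1-carbonyl]-1,3-oxazolidin-2-one, via B-alkyl-9-BBN borane 11 (not isolated)
Conditions: 9-BBN (1.3 equiv), THF, 0 °C to rt; then PdCl2(dppf) (10 mol %), AsPh3 (10 mol %), aq. K3PO4 (3 equiv), THF/DMF, 0.01 M, rt to 45 °C
Reagents that add atoms: none
Why: 9-BBN adds only to the monosubstituted vinyl group (boron to C6; the trisubstituted iodoalkene is inert to this hindered borane), and after activation by aqueous phosphate the B-alkyl borate transmetalates onto the alkenylpalladium iodide formed by oxidative addition of zerovalent palladium into the C1–I bond of the same molecule; reductive elimination then forms C1–C6. This is an intramolecular B-alkyl Suzuki–Miyaura coupling, whose closest precedent is the hydroboration/cyclization of halogenated 1,n-dienes to five- and six-membered cycloalkenes. The cyclohexene closes through a seven-membered palladacycle with C1=C2 endocyclic, a mode open only because the iodide is Z (iodine cis to C3) and the coupling proceeds with retention at C1. No new stereocentre is formed: C4 is carried over from step 4 and is R in 12 only because the double bond is already fixed at C1=C2 and cannot appear on the C6 side. The step needs chemoselective hydroboration (secured by the steric demand of 9-BBN), cyclization over oligomerization (0.01 M and the favourable six-membered ring) and integrity of C4 (once the vinyl group is consumed the imide α-hydrogen is no longer allylic, and allylic strain in the imide disfavours its removal by the mild base).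

Step 6
Reactants: 12 (4S)-4-benzyl-3-[(1R)-4-methylcyclohex-3-ene-1-carbonyl]-1,3-oxazolidin-2-one
Product: 15 (1R)-4-methylcyclohex-3-ene-1-carboxylic acid, via lithium percarboxylate 13 (not isolated), via lithium carboxylate 14 (not isolated)
Conditions: LiOH, H2O2, THF/H2O (3:1), 0 °C; then aq. Na2SO3; then HCl to pH 2
Reagents that add atoms: hydrogen peroxide, OO
Why: Lithium hydroperoxide attacks the exocyclic imide carbonyl selectively (Evans auxiliary cleavage), which should release the acid without epimerization of the α-centre and return the auxiliary.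

Step 7
Reactants: 15 (1R)-4-methylcyclohex-3-ene-1-carboxylic acid
Product: 17 1-[(1R)-4-methylcyclohex-3-en-1-yl]ethan-1-one, via acid chloride 16 (not isolated)
Conditions: (COCl)2 (1.2 equiv), DMF (cat.), CH2Cl2, 0 °C to rt; concentrate; then Me2CuLi (3 equiv, from MeLi and CuI), Et2O, −78 °C; MeOH, then aq. NH4Cl
Reagents that add atoms: lithium dimethylcuprate, [Li+].C[Cu-]C
Why: Oxalyl chloride with catalytic DMF forms the acid chloride without any base, and lithium dimethylcuprate transfers one methyl group to the acyl chloride at −78 °C without adding to the ketone that results (ketone synthesis from an acid chloride and an organocuprate), so the α-centre is never exposed to an enolizing base.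

Step 8
Reactants: 17 1-[(1R)-4-methylcyclohex-3-en-1-yl]ethan-1-one; 4 (2Z)-1-bromo-3-iodobut-2-ene
Product: 19 (4Z)-5-iodo-1-[(1R)-4-methylcyclohex-3-en-1-yl]hex-4-en-1-one, via lithium enolate 18 (not isolated)
Conditions: LiN(i-Pr)2 (1.05 equiv), THF, −78 °C; then 4 (1.2 equiv), DMPU, −78 to −40 °C
Reagents that add atoms: none
Why: Kinetic deprotonation at −78 °C occurs at the methyl group and not at the hindered ring methine, and the terminal enolate is C-alkylated by the reactive allylic bromide (regioselective kinetic enolate alkylation), which installs the second (Z)-alkenyl iodide and leaves C4 untouched.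

Step 9
Reactants: 19 (4Z)-5-iodo-1-[(1R)-4-methylcyclohex-3-en-1-yl]hex-4-en-1-one
Product: 20 (4R)-4-[(5Z)-6-iodohepta-1,5-dien-2-yl]-1-methylcyclohex-1-ene
Conditions: Ph3PCH3Br, KOt-Bu, THF, 0 °C; then 19, 0 °C
Reagents that add atoms: methyltriphenylphosphonium bromide, C[P+](c1ccccc1)(c1ccccc1)c1ccccc1.[Br-]
Why: Wittig methylenation with the non-stabilized ylide converts the ketone into the 1,1-disubstituted alkene at low temperature, where the α-methine should not epimerize and the alkenyl iodide is inert.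

Step 10
Reactants: 21 (6S)-8-bromo-2,6-dimethyloct-2-ene; 22 (2S)-3-bromo-2-methylpropan-1-ol
Product: 25 (2R,6R)-2,6,10-trimethylundec-9-en-1-ol, via (S)-citronellylmagnesium bromide 23 (not isolated), via chloromagnesium alkoxide 24 (not isolated)
Conditions: 21, Mg, THF, rt; 22, MeMgCl (1.0 equiv), THF, −20 °C; then combine, Li2CuCl4 (3 mol %), −20 °C to rt; aq. HCl
Reagents that add atoms: none
Why: Copper-catalysed Grignard cross-coupling (Kochi-type sp3–sp3 coupling) joins the citronellyl Grignard reagent to the primary bromide of the magnesium alkoxide; neither stereocentre is at a reacting carbon, so C19 and C23 come unchanged from the chiral pool.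

Step 11
Reactants: 25 (2R,6R)-2,6,10-trimethylundec-9-en-1-ol
Product: 26 (2R,6S)-2,6,10-trimethylundecan-1-ol
Conditions: H2 (1 atm), Pd/C, EtOAc, rt
Reagents that add atoms: none
Why: Heterogeneous hydrogenation saturates the only alkene and does not touch the two stereocentres (the C6 descriptor changes only because the CIP priorities change).

Step 12
Reactants: 26 (2R,6S)-2,6,10-trimethylundecan-1-ol
Product: 27 (2R,6S)-2,6,10-trimethylundecanal
Conditions: TEMPO (10 mol %), PhI(OAc)2, CH2Cl2, rt
Reagents that add atoms: none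
Why: The oxoammonium (TEMPO) oxidation takes the primary alcohol to the aldehyde under neutral conditions, which should keep the epimerizable α-methyl centre intact.

Step 13
Reactants: 28 (6R)-8-bromo-2,6-dimethyloct-2-ene; 27 (2R,6S)-2,6,10-trimethylundecanal
Product: 31 (6R,10R,14S)-2,6,10,14,18-pentamethylnonadec-2-en-9-ol (both C9 epimers), via (R)-citronellylmagnesium bromide 29 (not isolated), via bromomagnesium alkoxide 30 (not isolated)
Conditions: 28, Mg, THF, rt; then 27, THF, −78 °C; aq. NH4Cl
Reagents that add atoms: none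
Why: Grignard addition to the aldehyde at low temperature forms the C17–C18 bond; the new carbinol centre is formed as a mixture, which does not matter because it is oxidized in the next step.

Step 14
Reactants: 31 (6R,10R,14S)-2,6,10,14,18-pentamethylnonadec-2-en-9-ol
Product: 32 (6R,10R,14S)-2,6,10,14,18-pentamethylnonadec-2-en-9-one
Conditions: Dess–Martin periodinane, CH2Cl2, 0 °C to rt
Reagents that add atoms: none
Why: Dess–Martin oxidation converts the secondary alcohol into the ketone under nearly neutral conditions, so the adjacent α-methyl centre (C19) should not epimerize.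

Step 15
Reactants: 32 (6R,10R,14S)-2,6,10,14,18-pentamethylnonadec-2-en-9-one
Product: 34 (4R,8R,12S)-4,8,12,16-tetramethyl-7-oxoheptadecanal, via secondary ozonide 33 (not isolated)
Conditions: O3, CH2Cl2, −78 °C; then PPh3, −78 °C to rt
Reagents that add atoms: ozone, [O-][O+]=O
Why: Ozonolysis with reductive work-up cleaves the only (trisubstituted) alkene to the aldehyde and acetone and leaves the saturated ketone and its α-centre untouched.

Step 16
Reactants: 34 (4R,8R,12S)-4,8,12,16-tetramethyl-7-oxoheptadecanal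
Product: 35 (4R,8R,12S)-1-hydroxy-4,8,12,16-tetramethylheptadecan-7-one
Conditions: NaBH4, EtOH/CH2Cl2 (3:7), −78 °C
Reagents that add atoms: none
Why: At −78 °C in ethanol/dichloromethane, borohydride reduces aldehydes far faster than ketones (chemoselective carbonyl reduction), so only the terminal aldehyde should be reduced.

Step 17
Reactants: 35 (4R,8R,12S)-1-hydroxy-4,8,12,16-tetramethylheptadecan-7-one
Product: 36 (4S,8R,12S)-1-iodo-4,8,12,16-tetramethylheptadecan-7-one
Conditions: I2, PPh3, imidazole, CH2Cl2, 0 °C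
Reagents that add atoms: iodine, II
Why: Appel-type iodination converts the primary alcohol into the iodide without affecting the ketone or any stereocentre (the C4 descriptor changes only because iodine changes the CIP priorities).

Step 18
Reactants: 36 (4S,8R,12S)-1-iodo-4,8,12,16-tetramethylheptadecan-7-one; 20 (4R)-4-[(5Z)-6-iodohepta-1,5-dien-2-yl]-1-methylcyclohex-1-ene
Product: 38 (6S,10R,14R,18Z)-2,6,10,14,18-pentamethyl-22-[(1R)-4-methylcyclohex-3-en-1-yl]tricosa-18,22-dien-11-one, via alkylzinc iodide 37 (not isolated)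
Conditions: Zn dust (activated with BrCH2CH2Br and Me3SiCl), DMA, 40 °C; then 20, PdCl2(dppf) (5 mol %), THF/DMA, 45 °C
Reagents that add atoms: none
Why: Direct zinc insertion into the primary C–I bond gives an alkylzinc iodide that tolerates the ketone, and palladium-catalysed Negishi coupling with the alkenyl iodide forms the C11–C12 bond with retention of the Z geometry, which completes the skeleton.

**Compound list**

1 | but-2-yn-1-ol | CC#CCO | starting material
2 | sodium 2,2-bis(2-methoxyethoxy)-3-methyl-2,5-dihydro-1,2-oxaluminol-2-uide (cyclic alkenylalanate) | CC1=CCO[Al-]1(OCCOC)OCCOC.[Na+] | intermediate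
3 | (2Z)-3-iodobut-2-en-1-ol | OC/C=C(/C)I | intermediate
4 | (2Z)-1-bromo-3-iodobut-2-ene | BrC/C=C(/C)I | intermediate
5 | (4S)-4-benzyl-1,3-oxazolidin-2-one | O=C1OC[C@H](Cc2ccccc2)N1 | starting material
6 | (2E)-but-2-enoyl chloride | C/C=C/C(=O)Cl | starting material
7 | lithium (4S)-4-benzyl-2-oxo-1,3-oxazolidin-3-ide | [Li+].O=C1OC[C@H](Cc2ccccc2)[N-]1 | intermediate
8 | (4S)-4-benzyl-3-[(2E)-but-2-enoyl]-1,3-oxazolidin-2-one | O=C1OC[C@H](Cc2ccccc2)N1C(=O)/C=C/C | intermediate
9 | sodium (1Z)-1-[(4S)-4-benzyl-2-oxo-1,3-oxazolidin-3-yl]buta-1,3-dien-1-olate | [Na+].O=C1OC[C@H](Cc2ccccc2)N1/C([O-])=C/C=C | intermediate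
10 | (4S)-4-benzyl-3-[(2S,4Z)-2-ethenyl-5-iodohex-4-enoyl]-1,3-oxazolidin-2-one | O=C1OC[C@H](Cc2ccccc2)N1C(=O)[C@H](C=C)C/C=C(/C)I | intermediate
11 | (4S)-4-benzyl-3-[(2R,4Z)-2-[2-(9-borabicyclo[3.3.1]nonan-9-yl)ethyl]-5-iodohex-4-enoyl]-1,3-oxazolidin-2-one | O=C1OC[C@H](Cc2ccccc2)N1C(=O)[C@H](CCB2C3CCCC2CCC3)C/C=C(/C)I | intermediate
12 | (4S)-4-benzyl-3-[(1R)-4-methylcyclohex-3-ene-1-carbonyl]-1,3-oxazolidin-2-one | O=C1OC[C@H](Cc2ccccc2)N1C(=O)[C@H]3CC=C(C)CC3 | intermediate
13 | lithium (1R)-4-methylcyclohex-3-ene-1-carboperoxoate | [Li+].[O-]OC(=O)[C@H]1CC=C(C)CC1 | intermediate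
14 | lithium (1R)-4-methylcyclohex-3-ene-1-carboxylate | [Li+].[O-]C(=O)[C@H]1CC=C(C)CC1 | intermediate
15 | (1R)-4-methylcyclohex-3-ene-1-carboxylic acid | OC(=O)[C@H]1CC=C(C)CC1 | intermediate
16 | (1R)-4-methylcyclohex-3-ene-1-carbonyl chloride | ClC(=O)[C@H]1CC=C(C)CC1 | intermediate
17 | 1-[(1R)-4-methylcyclohex-3-en-1-yl]ethan-1-one | CC(=O)[C@H]1CC=C(C)CC1 | intermediate
18 | lithium 1-[(1R)-4-methylcyclohex-3-en-1-yl]ethen-1-olate | [Li+].C=C([O-])[C@H]1CC=C(C)CC1 | intermediate
19 | (4Z)-5-iodo-1-[(1R)-4-methylcyclohex-3-en-1-yl]hex-4-en-1-one | O=C(CC/C=C(/C)I)[C@H]1CC=C(C)CC1 | intermediate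
20 | (4R)-4-[(5Z)-6-iodohepta-1,5-dien-2-yl]-1-methylcyclohex-1-ene | C=C(CC/C=C(/C)I)[C@H]1CC=C(C)CC1 | intermediate
21 | (6S)-8-bromo-2,6-dimethyloct-2-ene ((S)-citronellyl bromide) | BrCC[C@@H](C)CCC=C(C)C | starting material
22 | (2S)-3-bromo-2-methylpropan-1-ol | OC[C@H](C)CBr | starting material
23 | [(3S)-3,7-dimethyloct-6-en-1-yl]magnesium bromide | Br[Mg]CC[C@@H](C)CCC=C(C)C | intermediate
24 | chloromagnesium (2S)-3-bromo-2-methylpropan-1-olate | Cl[Mg]OC[C@H](C)CBr | intermediate
25 | (2R,6R)-2,6,10-trimethylundec-9-en-1-ol | OC[C@H](C)CCC[C@@H](C)CCC=C(C)C | intermediate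
26 | (2R,6S)-2,6,10-trimethylundecan-1-ol | OC[C@H](C)CCC[C@@H](C)CCCC(C)C | intermediate
27 | (2R,6S)-2,6,10-trimethylundecanal | O=C[C@H](C)CCC[C@@H](C)CCCC(C)C | intermediate
28 | (6R)-8-bromo-2,6-dimethyloct-2-ene ((R)-citronellyl bromide) | BrCC[C@H](C)CCC=C(C)C | starting material
29 | [(3R)-3,7-dimethyloct-6-en-1-yl]magnesium bromide | Br[Mg]CC[C@H](C)CCC=C(C)C | intermediate
30 | bromomagnesium (6R,10R,14S)-2,6,10,14,18-pentamethylnonadec-2-en-9-olate (C9 epimers) | CC(C)=CCC[C@@H](C)CCC(O[Mg]Br)[C@H](C)CCC[C@@H](C)CCCC(C)C | intermediate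
31 | (6R,10R,14S)-2,6,10,14,18-pentamethylnonadec-2-en-9-ol (C9 epimers) | CC(C)=CCC[C@@H](C)CCC(O)[C@H](C)CCC[C@@H](C)CCCC(C)C | intermediate
32 | (6R,10R,14S)-2,6,10,14,18-pentamethylnonadec-2-en-9-one | CC(C)=CCC[C@@H](C)CCC(=O)[C@H](C)CCC[C@@H](C)CCCC(C)C | intermediate
33 | 3,3-dimethyl-5-[(3R,7R,11S)-3,7,11,15-tetramethyl-6-oxohexadecyl]-1,2,4-trioxolane (secondary ozonide) | CC1(C)OOC(CC[C@@H](C)CCC(=O)[C@H](C)CCC[C@@H](C)CCCC(C)C)O1 | intermediate
34 | (4R,8R,12S)-4,8,12,16-tetramethyl-7-oxoheptadecanal | O=CCC[C@@H](C)CCC(=O)[C@H](C)CCC[C@@H](C)CCCC(C)C | intermediate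
35 | (4R,8R,12S)-1-hydroxy-4,8,12,16-tetramethylheptadecan-7-one | OCCC[C@@H](C)CCC(=O)[C@H](C)CCC[C@@H](C)CCCC(C)C | intermediate
36 | (4S,8R,12S)-1-iodo-4,8,12,16-tetramethylheptadecan-7-one | ICCC[C@@H](C)CCC(=O)[C@H](C)CCC[C@@H](C)CCCC(C)C | intermediate
37 | iodo[(4S,8R,12S)-4,8,12,16-tetramethyl-7-oxoheptadecyl]zinc | I[Zn]CCC[C@@H](C)CCC(=O)[C@H](C)CCC[C@@H](C)CCCC(C)C | intermediate
38 | (6S,10R,14R,18Z)-2,6,10,14,18-pentamethyl-22-[(1R)-4-methylcyclohex-3-en-1-yl]tricosa-18,22-dien-11-one | C=C(CC/C=C(/C)CCC[C@@H](C)CCC(=O)[C@H](C)CCC[C@@H](C)CCCC(C)C)[C@H]1CC=C(C)CC1 | target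

**Step count and risks**

Total step count: 18.
Longest linear sequence: 9 steps (1 → 3 → 4 → 10 → 12 → 15 → 17 → 19 → 20 → 38; steps 1, 2, 4, 5, 6, 7, 8, 9, 18); the chain branch (steps 10 to 18) is equally long.

Steps most likely to fail:

Step 4. The sodium dienolate may be alkylated at the γ-carbon instead of the α-carbon, or the α-vinyl imide may slip into conjugation during reaction or work-up, which would erode or destroy C4. Fallback (sets out from 5 and 4, returns at 10): the vinyl group is carried in masked form. γ-Butyrolactone is opened with PhSeNa (from PhSeSePh and NaBH4, DMF, 110 °C) to 4-(phenylselanyl)butanoic acid F1. F1 is attached to the auxiliary (PivCl, Et3N; then 7 made from 5) to give (4S)-4-benzyl-3-[4-(phenylselanyl)butanoyl]-1,3-oxazolidin-2-one F2. Ordinary Evans alkylation of its (Z)-sodium enolate with 4 should give (4S)-4-benzyl-3-[(2S,4Z)-5-iodo-2-[2-(phenylselanyl)ethyl]hex-4-enoyl]-1,3-oxazolidin-2-one F3. Oxidation (H2O2, pyridine, CH2Cl2, 0 °C) gives the selenoxide (4S)-4-benzyl-3-[(2S,4Z)-5-iodo-2-[2-(benzeneseleninyl)ethyl]hex-4-enoyl]-1,3-oxazolidin-2-one F4, whose syn-elimination at room temperature unmasks the vinyl group and delivers 10.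

Step 5. Under the aqueous base of the coupling the imide may be hydrolysed or epimerized, or the alkenylpalladium intermediate may couple between molecules, so that the ring does not close cleanly. Fallback (sets out from 10, returns at 17): the same C1–C6 bond is closed by a base-free Negishi cyclization at the amide stage. 10 is hydroborated as in step 5 and borane 11 is oxidized (NaBO3·4H2O, THF/H2O) to (4S)-4-benzyl-3-[(2S,4Z)-2-(2-hydroxyethyl)-5-iodohex-4-enoyl]-1,3-oxazolidin-2-one F5. F5 lactonizes (cat. TsOH, CH2Cl2) to (3S)-3-[(2Z)-3-iodobut-2-en-1-yl]oxolan-2-one F6 with release of 5. Opening with Me(MeO)NH·HCl/AlMe3 gives (2S,4Z)-2-(2-hydroxyethyl)-5-iodo-N-methoxy-N-methylhex-4-enamide F7, and I2/PPh3/imidazole gives (2S,4Z)-5-iodo-2-(2-iodoethyl)-N-methoxy-N-methylhex-4-enamide F8. Zinc insertion into the alkyl iodide only (Zn dust, DMA, 40 °C) gives iodo[(3S,5Z)-6-iodo-3-[methoxy(methyl)carbamoyl]hept-5-en-1-yl]zinc F9, which should cyclize with PdCl2(dppf) at high dilution to (1R)-N-methoxy-N,4-dimethylcyclohex-3-ene-1-carboxamide F10. MeMgBr (THF, 0 °C) then gives 17.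

Step 8. Proton transfer between the kinetic enolate and the product ketone may lead to polyalkylation, to the regioisomeric enolate and to epimerization of the ring stereocentre. Fallback (sets out from 15, returns at 19): the alkylation site is fixed by a β-keto ester and only weak base is used. 15 is activated with carbonyldiimidazole to 1H-imidazol-1-yl[(1R)-4-methylcyclohex-3-en-1-yl]methanone F11 and condensed with potassium methyl malonate (MgCl2, Et3N, MeCN) to methyl 3-[(1R)-4-methylcyclohex-3-en-1-yl]-3-oxopropanoate F12. Alkylation at the doubly activated carbon (K2CO3, acetone, 4) gives methyl (4Z)-5-iodo-2-[(1R)-4-methylcyclohex-3-ene-1-carbonyl]hex-4-enoate F13. Saponification (LiOH, THF/H2O) and acidification give (4Z)-5-iodo-2-[(1R)-4-methylcyclohex-3-ene-1-carbonyl]hex-4-enoic acid F14, which should lose carbon dioxide on gentle warming to deliver 19.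

Further compounds
F1 | step 4 | 4-(phenylselanyl)butanoic acid | OC(=O)CCC[Se]c1ccccc1
F2 | step 4 | (4S)-4-benzyl-3-[4-(phenylselanyl)butanoyl]-1,3-oxazolidin-2-one | O=C1OC[C@H](Cc2ccccc2)N1C(=O)CCC[Se]c3ccccc3
F3 | step 4 | (4S)-4-benzyl-3-[(2S,4Z)-5-iodo-2-[2-(phenylselanyl)ethyl]hex-4-enoyl]-1,3-oxazolidin-2-one | O=C1OC[C@H](Cc2ccccc2)N1C(=O)[C@H](CC[Se]c3ccccc3)C/C=C(/C)I
F4 | step 4 | (4S)-4-benzyl-3-[(2S,4Z)-5-iodo-2-[2-(benzeneseleninyl)ethyl]hex-4-enoyl]-1,3-oxazolidin-2-one | O=C1OC[C@H](Cc2ccccc2)N1C(=O)[C@H](CC[Se](=O)c3ccccc3)C/C=C(/C)I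
F5 | step 5 | (4S)-4-benzyl-3-[(2S,4Z)-2-(2-hydroxyethyl)-5-iodohex-4-enoyl]-1,3-oxazolidin-2-one | O=C1OC[C@H](Cc2ccccc2)N1C(=O)[C@H](CCO)C/C=C(/C)I
F6 | step 5 | (3S)-3-[(2Z)-3-iodobut-2-en-1-yl]oxolan-2-one | O=C1OCC[C@@H]1C/C=C(/C)I
F7 | step 5 | (2S,4Z)-2-(2-hydroxyethyl)-5-iodo-N-methoxy-N-methylhex-4-enamide | CON(C)C(=O)[C@H](CCO)C/C=C(/C)I
F8 | step 5 | (2S,4Z)-5-iodo-2-(2-iodoethyl)-N-methoxy-N-methylhex-4-enamide | CON(C)C(=O)[C@H](CCI)C/C=C(/C)I
F9 | step 5 | iodo[(3S,5Z)-6-iodo-3-[methoxy(methyl)carbamoyl]hept-5-en-1-yl]zinc | CON(C)C(=O)[C@H](CC[Zn]I)C/C=C(/C)I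
F10 | step 5 | (1R)-N-methoxy-N,4-dimethylcyclohex-3-ene-1-carboxamide | CON(C)C(=O)[C@H]1CC=C(C)CC1
F11 | step 8 | 1H-imidazol-1-yl[(1R)-4-methylcyclohex-3-en-1-yl]methanone | O=C([C@H]1CC=C(C)CC1)n1ccnc1
F12 | step 8 | methyl 3-[(1R)-4-methylcyclohex-3-en-1-yl]-3-oxopropanoate | COC(=O)CC(=O)[C@H]1CC=C(C)CC1
F13 | step 8 | methyl (4Z)-5-iodo-2-[(1R)-4-methylcyclohex-3-ene-1-carbonyl]hex-4-enoate | COC(=O)C(C/C=C(/C)I)C(=O)[C@H]1CC=C(C)CC1
F14 | step 8 | (4Z)-5-iodo-2-[(1R)-4-methylcyclohex-3-ene-1-carbonyl]hex-4-enoic acid | OC(=O)C(C/C=C(/C)I)C(=O)[C@H]1CC=C(C)CC1
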